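**Strategy.** The chroman is disconnected across its dihydropyran ring (O1, C2, C3, C4, C4a, C8a): C3–C4 is an ethylene unit lying between the electron-rich aryl carbon C4a (ortho to O1) and the O-bearing quaternary C2. A catalytic asymmetric oxa-Povarov-type [4+2] annulation joins an O-aryl oxocarbenium ion (C4a=C8a–O1=C2, carrying the whole side chain) with phenyl vinyl sulfide, forming C3–C2 and C4–C4a and setting C2 in one operation. Its precursor is an open-chain aryl enol ether made by methylenation of an aryl ester; the two side-chain stereocentres come from (R)-citronellyl bromide and (S)-3-bromo-2-methylpropanol. Desulfurisation and O-demethylation finish the synthesis.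

Key step: step 6

Remark: C8' of the side chain carries the descriptor S in all 11'-ene compounds only because the 11',12'-double bond raises the CIP rank of the chain end; the spatial arrangement is that of the SMILES strings.
Remark: the enantiomer of the chiral acid in step 6 is the one that delivers 2R; it has to be assigned in a trial run.

Step 1
Reactants: 1 (R)-citronellyl bromide; 2 (S)-3-bromo-2-methylpropan-1-ol
Product: 5 (2R,6S)-2,6,10-trimethylundec-9-en-1-ol, via citronellylmagnesium bromide 3 (not isolated), via chloromagnesium alkoxide 4 (not isolated)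
Conditions: 1, Mg, THF, 40 °C (gives 3); 2, MeMgCl (1.0 equiv), THF, −30 °C (gives 4); 3 (1.5 equiv) added to 4, Li2CuCl4 (5 mol%), THF, −30 °C to rt; 1 M HCl work-up
Reagents that add atoms: none
Why: A copper-catalysed sp3–sp3 Grignard–alkyl bromide cross-coupling displaces the primary bromide of the pre-formed magnesium alkoxide, and both stereocentres are carried in unchanged from 1 and 2 because neither sits at a reacting carbon.

Step 2
Reactants: 5 (2R,6S)-2,6,10-trimethylundec-9-en-1-ol
Product: 6 (6S,10R)-11-bromo-2,6,10-trimethylundec-2-ene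
Conditions: CBr4, PPh3, CH2Cl2, 0 °C
Reagents that add atoms: carbon tetrabromide, BrC(Br)(Br)Br
Why: The Appel reaction converts the primary alcohol into the bromide under neutral conditions that touch neither the trisubstituted alkene nor the adjacent stereocentre.

Step 3
Reactants: 6 (6S,10R)-11-bromo-2,6,10-trimethylundec-2-ene; 7 β-propiolactone
Product: 9 (5R,9S)-5,9,13-trimethyltetradec-12-enoic acid, via Grignard reagent 8 (not isolated)
Conditions: Mg, THF, 40 °C; then 7, CuBr·SMe2 (5 mol%), THF–Me2S, −20 to 0 °C; 1 M HCl work-up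
Reagents that add atoms: none
Why: Under copper catalysis the Grignard reagent opens β-propiolactone by SN2 attack at the O–CH2 carbon (alkyl–oxygen cleavage), which adds C2, C1' and C2' and gives the carboxylic acid directly.

Step 4
Reactants: 9 (5R,9S)-5,9,13-trimethyltetradec-12-enoic acid; 10 4-methoxy-2-methylphenol
Product: 11 4-methoxy-2-methylphenyl (5R,9S)-5,9,13-trimethyltetradec-12-enoate
Conditions: DCC, DMAP (10 mol%), CH2Cl2, 0 °C to rt
Reagents that add atoms: none
Why: Steglich esterification acylates the hindered phenol under mild conditions in which no stereocentre is at risk.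

Step 5
Reactants: 11 4-methoxy-2-methylphenyl (5R,9S)-5,9,13-trimethyltetradec-12-enoate
Product: 12 4-methoxy-2-methyl-1-{[(6R,10S)-6,10,14-trimethylpentadeca-1,13-dien-2-yl]oxy}benzene
Conditions: Cp2TiMe2 (2.5 equiv), toluene–THF, 65 °C, dark; filtration through basic alumina
Reagents that add atoms: dimethyltitanocene Cp2TiMe2, C[Ti](C)(C1C=CC=C1)C1C=CC=C1
Why: Petasis methylenation (titanocene methylidene, [2+2] addition and cycloreversion) turns the ester carbonyl into the 1,1-disubstituted enol ether under non-acidic conditions, so that the new =CH2 carbon later becomes the C2 methyl group of the chroman.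

Step 6
Reactants: 12 aryl enol ether; 13 phenyl vinyl sulfide
Product: 14 (2R)-6-methoxy-2,8-dimethyl-4-(phenylsulfanyl)-2-[(4R,8S)-4,8,12-trimethyltridec-11-en-1-yl]-3,4-dihydro-2H-chromene (both C4 epimers)
Conditions: chiral BINOL-derived N-triflyl imidodiphosphorimidate Brønsted acid (IDPi, 5 mol%), 13 (3 equiv), 5 Å molecular sieves, CH2Cl2, −60 °C; Et3N quench
Reagents that add atoms: none
Why: Proposed new method: protonation of the enol ether CH2 by the confined chiral acid gives an O-aryl oxocarbenium ion at C2 paired with the chiral anion, the β-carbon of 13 adds to C2 (bond C3–C2), the resulting thionium carbon C4 is captured by the only free ortho carbon of ring A (bond C4–C4a), and loss of the arene proton returns the catalyst. The closest known reaction type is the Lewis-acid-mediated oxa-Povarov reaction, a formal inverse-electron-demand [4+2] of aryl oxocarbenium ions with alkenes that is known in racemic form and mainly with aldehyde-derived cations, while ion pairing with confined imidodiphosphorimidate anions is an established way to control additions to aliphatic oxocarbenium ions. The dihydropyran ring closes by a 6-exo-trig Friedel–Crafts attack of C4a on the thionium ion. The configuration at C2 is set by the catalyst, whose pocket must tell the methyl group from the CH2 chain, whereas the C4 centre forms as a mixture and is erased in step 7. Regioselectivity is secured by the C8 methyl group, which blocks the other ortho position, and chemoselectivity by the far higher basicity of the enol ether compared with the remote trisubstituted alkene and by the excess of the more nucleophilic vinyl sulfide.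

Step 7
Reactants: 14 4-(phenylsulfanyl)chroman methyl ether
Product: 15 (2R)-6-methoxy-2,8-dimethyl-2-[(4R,8S)-4,8,12-trimethyltridec-11-en-1-yl]-3,4-dihydro-2H-chromene
Conditions: Bu3SnH (3 equiv), AIBN (0.2 equiv), toluene, 110 °C
Reagents that add atoms: none
Why: In this radical chain desulfurisation the stannyl radical attacks sulfur and releases the benzylic C4 radical, which takes hydrogen from Bu3SnH, while the isolated trisubstituted alkene and the C2 centre are inert.

Step 8
Reactants: 15 6-O-methyl ether of the target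
Product: 16 (2R)-2,8-dimethyl-2-[(4R,8S)-4,8,12-trimethyltridec-11-en-1-yl]-3,4-dihydro-2H-chromen-6-ol
Conditions: NaSEt (6 equiv), DMF, 130 °C, argon; dilute HCl work-up
Reagents that add atoms: none
Why: Ethanethiolate cleaves the aryl methyl ether by SN2 attack at the methyl carbon, whereas the tertiary O1–C2 ether cannot react in this way and the alkene is untouched.

**Compound list**

1 | (R)-citronellyl bromide, (6R)-8-bromo-2,6-dimethyloct-2-ene | CC(C)=CCC[C@@H](C)CCBr | starting material
2 | (S)-3-bromo-2-methylpropan-1-ol | BrC[C@@H](C)CO | starting material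
3 | [(3R)-3,7-dimethyloct-6-en-1-yl]magnesium bromide | CC(C)=CCC[C@@H](C)CC[Mg]Br | intermediate
4 | chloromagnesium (2S)-3-bromo-2-methylpropan-1-olate | BrC[C@@H](C)CO[Mg]Cl | intermediate
5 | (2R,6S)-2,6,10-trimethylundec-9-en-1-ol | CC(C)=CCC[C@@H](C)CCC[C@@H](C)CO | intermediate
6 | (6S,10R)-11-bromo-2,6,10-trimethylundec-2-ene | CC(C)=CCC[C@@H](C)CCC[C@@H](C)CBr | intermediate
7 | β-propiolactone (oxetan-2-one) | O=C1CCO1 | starting material
8 | [(2R,6S)-2,6,10-trimethylundec-9-en-1-yl]magnesium bromide | CC(C)=CCC[C@@H](C)CCC[C@@H](C)C[Mg]Br | intermediate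
9 | (5R,9S)-5,9,13-trimethyltetradec-12-enoic acid | CC(C)=CCC[C@@H](C)CCC[C@@H](C)CCCC(=O)O | intermediate
10 | 4-methoxy-2-methylphenol | COc1ccc(O)c(C)c1 | starting material
11 | 4-methoxy-2-methylphenyl (5R,9S)-5,9,13-trimethyltetradec-12-enoate | CC(C)=CCC[C@@H](C)CCC[C@@H](C)CCCC(=O)Oc1ccc(OC)cc1C | intermediate
12 | 4-methoxy-2-methyl-1-{[(6R,10S)-6,10,14-trimethylpentadeca-1,13-dien-2-yl]oxy}benzene | CC(C)=CCC[C@@H](C)CCC[C@@H](C)CCCC(=C)Oc1ccc(OC)cc1C | intermediate
13 | phenyl vinyl sulfide | C=CSc1ccccc1 | starting material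
14 | (2R)-6-methoxy-2,8-dimethyl-4-(phenylsulfanyl)-2-[(4R,8S)-4,8,12-trimethyltridec-11-en-1-yl]-3,4-dihydro-2H-chromene (C4 epimers) | CC(C)=CCC[C@@H](C)CCC[C@@H](C)CCC[C@]1(C)CC(Sc3ccccc3)c2cc(OC)cc(C)c2O1 | intermediate
15 | (2R)-6-methoxy-2,8-dimethyl-2-[(4R,8S)-4,8,12-trimethyltridec-11-en-1-yl]-3,4-dihydro-2H-chromene | CC(C)=CCC[C@@H](C)CCC[C@@H](C)CCC[C@]1(C)CCc2cc(OC)cc(C)c2O1 | intermediate
16 | (2R)-2,8-dimethyl-2-[(4R,8S)-4,8,12-trimethyltridec-11-en-1-yl]-3,4-dihydro-2H-chromen-6-ol | CC(C)=CCC[C@@H](C)CCC[C@@H](C)CCC[C@]1(C)CCc2cc(O)cc(C)c2O1 | target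

**Total step count:** 8. **Longest linear sequence:** 8 steps (1 to 16).

**Steps most likely to fail**

1. Step 6 (Proposed new method). The catalyst pocket may discriminate poorly between the methyl group and the CH2 chain at the oxocarbenium carbon. Cationic oligomerisation of the enol ether or of the vinyl sulfide may outrun the annulation, and traces of water may hydrolyse the cation. The fallback uses known chemistry, sets out from phenol 10 and bromide 6, and comes back at 15. Phenol 10 is alkylated at its free ortho position with methyl vinyl ketone under acid catalysis to give 4-(2-hydroxy-5-methoxy-3-methylphenyl)butan-2-one F1. Wittig methylenation with excess Ph3P=CH2 gives 4-methoxy-2-methyl-6-(3-methylbut-3-en-1-yl)phenol F2. An enantioselective Wacker-type oxypalladation with methoxycarbonylation [Pd(OCOCF3)2, the Bn-BOXAX enantiomer that delivers 2S, p-benzoquinone, CO, MeOH] forms the O1–C2 bond and gives methyl 2-[(2S)-6-methoxy-2,8-dimethyl-3,4-dihydro-2H-chromen-2-yl]acetate F3. Reduction with LiAlH4 gives 2-[(2S)-6-methoxy-2,8-dimethyl-3,4-dihydro-2H-chromen-2-yl]ethan-1-ol F4, and TsCl in pyridine gives 2-[(2S)-6-methoxy-2,8-dimethyl-3,4-dihydro-2H-chromen-2-yl]ethyl 4-methylbenzenesulfonate F5. Coupling of F5 with Grignard reagent 8 (made from 6 as in step 3) under Li2CuCl4 catalysis gives 15.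

2. Step 5. Methylenation of the hindered aryl ester may stop short, and the acid-labile enol ether may hydrolyse or suffer double-bond migration during isolation. The fallback sets out from acid 9 and comes back at 12. Acid 9 reacts with MeLi (2.2 equiv) to give (6R,10S)-6,10,14-trimethylpentadec-13-en-2-one F6. Kinetic deprotonation (LDA, THF, −78 °C) and trapping with PhNTf2 gives (6R,10S)-6,10,14-trimethylpentadeca-1,13-dien-2-yl trifluoromethanesulfonate F7. Palladium-catalysed C–O coupling of F7 with phenol 10 [Pd2(dba)3, 2-(di-tert-butylphosphino)biphenyl, NaOtBu, toluene] gives 12.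

3. Step 1. Substitution at the β-branched bromide may be slow, so that Grignard homocoupling and ring closure of the bromo alkoxide to an oxetane compete. The fallback sets out from 1 and 2 and comes back at 5. Alcohol 2 is silylated (TBSCl, imidazole) to [(2S)-3-bromo-2-methylpropoxy](tert-butyl)dimethylsilane F8. Bromide 1 is converted with zinc dust (cat. I2, DMA) into [(3R)-3,7-dimethyloct-6-en-1-yl]zinc bromide F9. A nickel-catalysed alkyl–alkyl Negishi coupling of F8 with F9 [Ni(cod)2, s-Bu-Pybox, DMA, rt] gives tert-butyldimethyl{[(2R,6S)-2,6,10-trimethylundec-9-en-1-yl]oxy}silane F10, and TBAF in THF gives 5.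

**Further compounds**

F1 | step 6 | 4-(2-hydroxy-5-methoxy-3-methylphenyl)butan-2-one | CC(=O)CCc1cc(OC)cc(C)c1O
F2 | step 6 | 4-methoxy-2-methyl-6-(3-methylbut-3-en-1-yl)phenol | CC(=C)CCc1cc(OC)cc(C)c1O
F3 | step 6 | methyl 2-[(2S)-6-methoxy-2,8-dimethyl-3,4-dihydro-2H-chromen-2-yl]acetate | COC(=O)C[C@]1(C)CCc2cc(OC)cc(C)c2O1
F4 | step 6 | 2-[(2S)-6-methoxy-2,8-dimethyl-3,4-dihydro-2H-chromen-2-yl]ethan-1-ol | OCC[C@]1(C)CCc2cc(OC)cc(C)c2O1
F5 | step 6 | 2-[(2S)-6-methoxy-2,8-dimethyl-3,4-dihydro-2H-chromen-2-yl]ethyl 4-methylbenzenesulfonate | Cc1ccc(cc1)S(=O)(=O)OCC[C@]1(C)CCc2cc(OC)cc(C)c2O1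
F6 | step 5 | (6R,10S)-6,10,14-trimethylpentadec-13-en-2-one | CC(C)=CCC[C@@H](C)CCC[C@@H](C)CCCC(C)=O
F7 | step 5 | (6R,10S)-6,10,14-trimethylpentadeca-1,13-dien-2-yl trifluoromethanesulfonate | CC(C)=CCC[C@@H](C)CCC[C@@H](C)CCCC(=C)OS(=O)(=O)C(F)(F)F
F8 | step 1 | [(2S)-3-bromo-2-methylpropoxy](tert-butyl)dimethylsilane | BrC[C@@H](C)CO[Si](C)(C)C(C)(C)C
F9 | step 1 | [(3R)-3,7-dimethyloct-6-en-1-yl]zinc bromide | CC(C)=CCC[C@@H](C)CC[Zn]Br
F10 | step 1 | tert-butyldimethyl{[(2R,6S)-2,6,10-trimethylundec-9-en-1-yl]oxy}silane | CC(C)=CCC[C@@H](C)CCC[C@@H](C)CO[Si](C)(C)C(C)(C)C
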